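The route rests on closing ring A last, by a [3+3] annulation onto a ring-B enone. It exploits that the quaternary carbons C-10 and C-4 (abietane numbering), 1,3-related across C-5 in ring A, are an enone β-carbon and an ester α-carbon in a monocyclic precursor. In one flask, copper-catalysed conjugate addition of a 3-chloropropyl Grignard reagent forms C-1–C-10 anti to the C-5 substituent, and the C-4 ester enolate then displaces the chloride to form C-3–C-4, giving the trans-decalin with both quaternary centres. The precursor is a 4-substituted 3-methylcyclohexenone; the trapped C-8 enol ether later carries the C-9 side chain and the C-8 carboxyl.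

Key step: step 4

Remark on numbering and assumptions: atoms are numbered as in abietane. Ring A is C-1, C-2, C-3, C-4, C-5, C-10; ring B is C-5 to C-10. C-18 is the carboxyl and C-19 the methyl on C-4, C-20 the methyl on C-10, C-14 the carboxyl on C-8; the side chain on C-9 is C-11, C-12, C-13 (C=O) and the isopropyl group. Compounds 1, 3, 7 and 11 are taken as commercial. The propanoate α-carbon (C-4) is carried as an epimer mixture until step 4, where it is enolised and set.

Step 1
Reactants: 1 2-methylcyclohex-2-en-1-one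
Product: 2 (1S)-2-methylcyclohex-2-en-1-ol
Conditions: (R)-2-methyl-CBS-oxazaborolidine (10 mol %), BH3·SMe2, THF, −20 °C
Reagents that add atoms: none
Why: Corey–Bakshi–Shibata reduction should give 1,2-reduction only, and with the trisubstituted alkenyl flank acting as the large group the (R)-oxazaborolidine should deliver hydride to the face that gives the (S)-carbinol.

Step 2
Reactants: 2 (1S)-2-methylcyclohex-2-en-1-ol; 3 trimethyl orthopropionate
Product: 5 methyl 2-[(1S)-2-methylcyclohex-2-en-1-yl]propanoate, via ketene acetal 4 (not isolated)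
Conditions: EtCO2H (cat.), neat, 140 °C, MeOH distilled off
Reagents that add atoms: none
Why: Johnson–Claisen rearrangement: the suprafacial [3,3] shift of ketene acetal 4 should transfer the C–O stereocentre to the new C-4–C-5 bond (C-5 set as S), move the alkene to C-9=C-10 and bring in C-4 with C-18 and C-19.

Step 3
Reactants: 5 methyl 2-[(1S)-2-methylcyclohex-2-en-1-yl]propanoate
Product: 6 methyl 2-[(1S)-2-methyl-4-oxocyclohex-2-en-1-yl]propanoate
Conditions: dirhodium tetracaprolactamate Rh2(cap)4 (1 mol %), tBuOOH, K2CO3, CH2Cl2, 23 °C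
Reagents that add atoms: tert-butyl hydroperoxide, CC(C)(C)OO
Why: Radical allylic C–H oxidation should take place at the unhindered secondary allylic CH2 (C-8) and not at the hindered tertiary C-5–H, giving the β-methyl enone with C-5 untouched.

Step 4
Reactants: 6 methyl 2-[(1S)-2-methyl-4-oxocyclohex-2-en-1-yl]propanoate; 7 1-bromo-3-chloropropane
Product: 10 methyl (1R,4aS,8aR)-1,4a-dimethyl-6-(triethylsilyloxy)-1,2,3,4,4a,7,8,8a-octahydronaphthalene-1-carboxylate, via 3-chloropropylmagnesium bromide 8 (not isolated), via chloropropyl silyl enol ether 9 (not isolated)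
Conditions: 7, activated Mg (from MgCl2 and K), THF, −78 °C; then 6, CuBr·SMe2 (10 mol %), Et3SiCl (1.1 equiv), DMPU, THF, −78 °C; then LiN(iPr)2 (1.3 equiv), THF/DMPU, −78 → 23 °C
Reagents that add atoms: chlorotriethylsilane, CC[Si](Cl)(CC)CC
Why: Copper-catalysed 1,4-addition of Grignard reagent 8, accelerated and trapped by the chlorosilane, should attack the enone β-carbon C-10 axially and anti to the pseudoaxial C-5 substituent, so C-1 enters trans to the C-4 branch and the ketone stays masked as enol ether 9; LiN(iPr)2 can then deprotonate only the ester α-carbon C-4. The C-4 enolate should displace the chloride at C-3 in a 6-exo-tet alkylation through a chair, closing ring A trans-fused. The closest known reaction type is the bifunctional-reagent annulation (conjugate addition, then intramolecular enolate alkylation), here with the ester enolate as the second nucleophile. C-10 is controlled by the C-5 stereocentre; C-4 is controlled by allylic 1,3-strain, which holds the C-5–H bond in the enolate plane so that the ring closes with C-18 equatorial (α) and the C-19 methyl axial (β). The step needs 1,4- over 1,2-addition (monovalent copper and chlorosilane), survival of the γ-chloroalkyl Grignard reagent (made and used at −78 °C) and ester-enolate over ketone-enolate alkylation (secured by the silyl enol ether).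

Step 5
Reactants: 10 methyl (1R,4aS,8aR)-1,4a-dimethyl-6-(triethylsilyloxy)-1,2,3,4,4a,7,8,8a-octahydronaphthalene-1-carboxylate; 11 4-methylpent-1-en-3-one
Product: 13 methyl (1R,4aS,5R,8aR)-1,4a-dimethyl-5-[4-methyl-3-(triethylsilyloxy)pent-2-en-1-yl]-6-oxodecahydronaphthalene-1-carboxylate, via C-9 epimer 12 (not isolated)
Conditions: HNTf2 (3 mol %), CH2Cl2, −78 °C; then DBU, CH2Cl2, 23 °C
Reagents that add atoms: none
Why: Mukaiyama–Michael addition: C-9 attacks the vinyl ketone axially on the α-face (anti to C-20) and the silyl group passes to the acceptor oxygen, freeing the C-8 ketone and masking the C-13 ketone as its enol ether, after which DBU should equilibrate the enolisable C-9 centre to the equatorial side chain (9α-H) with no aldol partner present.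

Step 6
Reactants: 13 methyl (1R,4aS,5R,8aR)-1,4a-dimethyl-5-[4-methyl-3-(triethylsilyloxy)pent-2-en-1-yl]-6-oxodecahydronaphthalene-1-carboxylate
Product: 15 methyl (1R,4aS,5R,8aR)-1,4a-dimethyl-5-(4-methyl-3-oxopentyl)-6-(trifluoromethanesulfonyloxy)-1,2,3,4,4a,5,8,8a-octahydronaphthalene-1-carboxylate, via silyl-protected alkenyl triflate 14 (not isolated)
Conditions: LiN(iPr)2, THF, −78 °C; PhNTf2, −78 → 0 °C; then 1 M HCl, THF, 0 °C
Reagents that add atoms: N-phenylbis(trifluoromethanesulfonimide), O=S(=O)(N(c1ccccc1)S(=O)(=O)C(F)(F)F)C(F)(F)F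
Why: Kinetic enolisation at the C-7 methylene (the C-9 methine is hindered and the side-chain carbonyl is masked) followed by enolate O-triflation should fix the C-7=C-8 alkene, and brief aqueous acid should hydrolyse the silyl enol ether to the C-13 ketone without touching the alkenyl triflate.

Step 7
Reactants: 15 methyl (1R,4aS,5R,8aR)-1,4a-dimethyl-5-(4-methyl-3-oxopentyl)-6-(trifluoromethanesulfonyloxy)-1,2,3,4,4a,5,8,8a-octahydronaphthalene-1-carboxylate
Product: 16 dimethyl (1R,4aS,5R,8aR)-1,4a-dimethyl-5-(4-methyl-3-oxopentyl)-1,2,3,4,4a,5,8,8a-octahydronaphthalene-1,6-dicarboxylate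
Conditions: Pd(OAc)2 (5 mol %), 1,3-bis(diphenylphosphino)propane, CO (1 atm), MeOH, Et3N, DMF, 60 °C
Reagents that add atoms: carbon monoxide, [C-]#[O+]; methanol, CO
Why: Palladium-catalysed methoxycarbonylation of the alkenyl triflate (oxidative addition, CO insertion, methanolysis) should place C-14 on C-8 with the alkene held at C-7=C-8, the ketone and the hindered ester being inert.

Step 8
Reactants: 16 dimethyl (1R,4aS,5R,8aR)-1,4a-dimethyl-5-(4-methyl-3-oxopentyl)-1,2,3,4,4a,5,8,8a-octahydronaphthalene-1,6-dicarboxylate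
Product: 17 (1R,4aS,5R,8aR)-1,4a-dimethyl-5-(4-methyl-3-oxopentyl)-1,2,3,4,4a,5,8,8a-octahydronaphthalene-1,6-dicarboxylic acid
Conditions: LiI, pyridine, reflux; then 1 M HCl
Reagents that add atoms: none
Why: Nucleophilic O-demethylation (SN2 attack of iodide on the ester methyl groups) should cleave both esters, including the hindered C-18 ester, under non-hydrolytic conditions that leave the enoate, the ketone and the four stereocentres untouched.

Compound list
1 | 2-methylcyclohex-2-en-1-one | CC1=CCCCC1=O | starting material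
2 | (1S)-2-methylcyclohex-2-en-1-ol | O[C@H]1CCCC=C1C | intermediate
3 | trimethyl orthopropionate (1,1,1-trimethoxypropane) | CCC(OC)(OC)OC | starting material
4 | 1-methoxy-1-{[(1S)-2-methylcyclohex-2-en-1-yl]oxy}prop-1-ene (ketene acetal, either alkene geometry) | CC=C(OC)O[C@H]1CCCC=C1C | intermediate (not isolated)
5 | methyl 2-[(1S)-2-methylcyclohex-2-en-1-yl]propanoate (both epimers at the propanoate α-carbon) | CC1=CCCC[C@H]1C(C)C(=O)OC | intermediate
6 | methyl 2-[(1S)-2-methyl-4-oxocyclohex-2-en-1-yl]propanoate (both epimers at the propanoate α-carbon) | CC1=CC(=O)CC[C@H]1C(C)C(=O)OC | intermediate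
7 | 1-bromo-3-chloropropane | ClCCCBr | starting material
8 | 3-chloropropylmagnesium bromide | ClCCC[Mg]Br | intermediate (not isolated)
9 | methyl 2-[(1S,2S)-2-(3-chloropropyl)-2-methyl-4-(triethylsilyloxy)cyclohex-3-en-1-yl]propanoate (both epimers at the propanoate α-carbon) | C1=C(O[Si](CC)(CC)CC)CC[C@@H](C(C)C(=O)OC)[C@]1(C)CCCCl | intermediate (not isolated)
10 | methyl (1R,4aS,8aR)-1,4a-dimethyl-6-(triethylsilyloxy)-1,2,3,4,4a,7,8,8a-octahydronaphthalene-1-carboxylate (trans-fused; both methyl groups on the same face, ester on the opposite face) | C1=C(O[Si](CC)(CC)CC)CC[C@@H]2[C@]1(C)CCC[C@@]2(C)C(=O)OC | intermediate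
11 | 4-methylpent-1-en-3-one (isopropyl vinyl ketone) | C=CC(=O)C(C)C | starting material
12 | methyl (1R,4aS,5S,8aR)-1,4a-dimethyl-5-[4-methyl-3-(triethylsilyloxy)pent-2-en-1-yl]-6-oxodecahydronaphthalene-1-carboxylate (C-9 epimer, axial side chain; enol ether of either geometry) | CC(C)C(O[Si](CC)(CC)CC)=CC[C@@H]1C(=O)CC[C@@H]2[C@]1(C)CCC[C@@]2(C)C(=O)OC | intermediate (not isolated)
13 | methyl (1R,4aS,5R,8aR)-1,4a-dimethyl-5-[4-methyl-3-(triethylsilyloxy)pent-2-en-1-yl]-6-oxodecahydronaphthalene-1-carboxylate (equatorial side chain; enol ether of either geometry) | CC(C)C(O[Si](CC)(CC)CC)=CC[C@H]1C(=O)CC[C@@H]2[C@]1(C)CCC[C@@]2(C)C(=O)OC | intermediate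
14 | methyl (1R,4aS,5R,8aR)-1,4a-dimethyl-5-[4-methyl-3-(triethylsilyloxy)pent-2-en-1-yl]-6-(trifluoromethanesulfonyloxy)-1,2,3,4,4a,5,8,8a-octahydronaphthalene-1-carboxylate | CC(C)C(O[Si](CC)(CC)CC)=CC[C@H]1C(OS(=O)(=O)C(F)(F)F)=CC[C@@H]2[C@]1(C)CCC[C@@]2(C)C(=O)OC | intermediate (not isolated)
15 | methyl (1R,4aS,5R,8aR)-1,4a-dimethyl-5-(4-methyl-3-oxopentyl)-6-(trifluoromethanesulfonyloxy)-1,2,3,4,4a,5,8,8a-octahydronaphthalene-1-carboxylate | CC(C)C(=O)CC[C@H]1C(OS(=O)(=O)C(F)(F)F)=CC[C@@H]2[C@]1(C)CCC[C@@]2(C)C(=O)OC | intermediate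
16 | dimethyl (1R,4aS,5R,8aR)-1,4a-dimethyl-5-(4-methyl-3-oxopentyl)-1,2,3,4,4a,5,8,8a-octahydronaphthalene-1,6-dicarboxylate | CC(C)C(=O)CC[C@H]1C(C(=O)OC)=CC[C@@H]2[C@]1(C)CCC[C@@]2(C)C(=O)OC | intermediate
17 | (1R,4aS,5R,8aR)-1,4a-dimethyl-5-(4-methyl-3-oxopentyl)-1,2,3,4,4a,5,8,8a-octahydronaphthalene-1,6-dicarboxylic acid (13-oxo-13,14-seco-abiet-7-ene-14,18-dioic acid) | CC(C)C(=O)CC[C@H]1C(C(=O)O)=CC[C@@H]2[C@]1(C)CCC[C@@]2(C)C(=O)O | target

Total step count: 8
Longest linear sequence: 8 steps (from 1 to 17)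

Steps most likely to fail

1. Step 4 (key step). The γ-chloroalkyl Grignard reagent may destroy itself by intramolecular 1,3-elimination to cyclopropane before it is transferred to copper. In the second stage, residual chlorosilane may O-silylate the ester enolate and stop the ring closure. Fallback: from 6 and 7, a nickel-catalysed reductive conjugate addition (NiCl2·glyme, neocuproine, Mn, Et3SiCl, DMF) couples the alkyl bromide directly with the enone, so no preformed γ-chloroalkyl metal is needed. It gives 9, now isolated and freed of chlorosilane. Treatment of 9 with LiN(iPr)2 in THF/DMPU as a second operation returns to the route at 10.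

2. Step 5. Facial selectivity at C-9 may be poor or the equilibration incomplete, and the silyl enol ether may be lost early, which would expose two enolisable ketones to step 6. Fallback: from 10, MeLi (THF, 0 °C) cleaves the Si–O bond to the lithium enolate, which adds to acrylonitrile at −78 °C; NaOMe in MeOH then equilibrates C-9 and gives methyl (1R,4aS,5R,8aR)-5-(2-cyanoethyl)-1,4a-dimethyl-6-oxodecahydronaphthalene-1-carboxylate F1. The nitrile α-protons are far less acidic than those of the ketone, so LiN(iPr)2 and PhNTf2 give methyl (1R,4aS,5R,8aR)-5-(2-cyanoethyl)-1,4a-dimethyl-6-(trifluoromethanesulfonyloxy)-1,2,3,4,4a,5,8,8a-octahydronaphthalene-1-carboxylate F2. Hydroxycarbonylation (Pd(OAc)2, 1,3-bis(diphenylphosphino)propane, CO, H2O, Et3N, DMF) gives (1R,4aS,5R,8aR)-5-(2-cyanoethyl)-1-(methoxycarbonyl)-1,4a-dimethyl-1,2,3,4,4a,5,8,8a-octahydronaphthalene-6-carboxylic acid F3 (locants as in 16). Excess iPrMgCl (THF, 0 → 23 °C, then aqueous HCl) adds to the nitrile only, the carboxylate and the hindered ester being inert, and gives (1R,4aS,5R,8aR)-1-(methoxycarbonyl)-1,4a-dimethyl-5-(4-methyl-3-oxopentyl)-1,2,3,4,4a,5,8,8a-octahydronaphthalene-6-carboxylic acid F4 (locants as in 16). LiI in pyridine as in step 8 then returns to the route at the target 17.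

3. Step 3. Hydrogen abstraction may be poorly regioselective (attack at the tertiary C-5–H with loss of the stereocentre) or the product may be over-oxidised. Fallback: from 5, mCPBA (CH2Cl2, 0 °C) gives methyl 2-[(2S)-1-methyl-7-oxabicyclo[4.1.0]heptan-2-yl]propanoate F5. PhSeNa (from PhSeSePh and NaBH4, EtOH) opens the epoxide at its secondary carbon to methyl 2-[(1S)-2-hydroxy-2-methyl-3-(phenylselanyl)cyclohexyl]propanoate F6. H2O2 with pyridine oxidises the selenide, and the selenoxide eliminates toward the ring CH2 to give methyl 2-[(1S)-2-hydroxy-2-methylcyclohex-3-en-1-yl]propanoate F7. Pyridinium chlorochromate, C5H5NH[CrO3Cl], in CH2Cl2 then effects the oxidative 1,3-transposition of the tertiary allylic alcohol and returns to the route at 6.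

Further compounds
F0 | step 4 | none | none
F1 | step 5 | methyl (1R,4aS,5R,8aR)-5-(2-cyanoethyl)-1,4a-dimethyl-6-oxodecahydronaphthalene-1-carboxylate | N#CCC[C@H]1C(=O)CC[C@@H]2[C@]1(C)CCC[C@@]2(C)C(=O)OC
F2 | step 5 | methyl (1R,4aS,5R,8aR)-5-(2-cyanoethyl)-1,4a-dimethyl-6-(trifluoromethanesulfonyloxy)-1,2,3,4,4a,5,8,8a-octahydronaphthalene-1-carboxylate | N#CCC[C@H]1C(OS(=O)(=O)C(F)(F)F)=CC[C@@H]2[C@]1(C)CCC[C@@]2(C)C(=O)OC
F3 | step 5 | (1R,4aS,5R,8aR)-5-(2-cyanoethyl)-1-(methoxycarbonyl)-1,4a-dimethyl-1,2,3,4,4a,5,8,8a-octahydronaphthalene-6-carboxylic acid (locants as in 16) | N#CCC[C@H]1C(C(=O)O)=CC[C@@H]2[C@]1(C)CCC[C@@]2(C)C(=O)OC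
F4 | step 5 | (1R,4aS,5R,8aR)-1-(methoxycarbonyl)-1,4a-dimethyl-5-(4-methyl-3-oxopentyl)-1,2,3,4,4a,5,8,8a-octahydronaphthalene-6-carboxylic acid (locants as in 16) | CC(C)C(=O)CC[C@H]1C(C(=O)O)=CC[C@@H]2[C@]1(C)CCC[C@@]2(C)C(=O)OC
F5 | step 3 | methyl 2-[(2S)-1-methyl-7-oxabicyclo[4.1.0]heptan-2-yl]propanoate (epoxide diastereomers) | CC12OC1CCC[C@H]2C(C)C(=O)OC
F6 | step 3 | methyl 2-[(1S)-2-hydroxy-2-methyl-3-(phenylselanyl)cyclohexyl]propanoate (diastereomers at the carbinol and selenide carbons) | CC1(O)C([Se]c2ccccc2)CCC[C@H]1C(C)C(=O)OC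
F7 | step 3 | methyl 2-[(1S)-2-hydroxy-2-methylcyclohex-3-en-1-yl]propanoate (carbinol diastereomers) | CC1(O)C=CCC[C@H]1C(C)C(=O)OC
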